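Per minute is the unit that lets flasks of different charge stand side by side, so I ask of each run what fraction of the remaining starting material it turns in a minute.

| flask | starting material | free catalyst | time |
|---|---|---|---|
| grey | 200 mM | 10.0 mM |  |
| green | 100 mM | 10.0 mM |  |
| violet | 200 mM | 20.0 mM |  |
| amber | 600 mM | 10.0 mM |  |
| teal | 200 mM | 65.0 mM | 9.4 min |

| grey run: time / min | grey run: [product] / mM | green run: time / min | green run: [product] / mM | violet run: time / min | violet run: [product] / mM | amber run: time / min | amber run: [product] / mM |
|---|---|---|---|---|---|---|---|
| 0.38 | 8.7 | 0.38 | 3.6 | 0.38 | 13.3 | 0.38 | 27.5 |
| 0.60 | 11.9 | 0.60 | 4.7 | 0.60 | 16.5 | 0.60 | 40.7 |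
| 0.94 | 18.9 | 0.94 | 5.6 | 0.94 | 23.6 | 0.94 | 65.3 |
| 1.5 | 34.4 | 1.5 | 10.8 | 1.5 | 39.7 | 1.5 | 100.9 |
| 2.4 | 47.4 | 2.4 | 16.2 | 2.4 | 54.0 | 2.4 | 152.5 |
| 3.7 | 66.9 | 3.7 | 27.9 | 3.7 | 76.7 | 3.7 | 219.9 |
| 5.9 | 91.3 | 5.9 | 33.5 | 5.9 | 107.2 | 5.9 | 317.5 |
| 9.4 | 115.4 | 9.4 | 47.4 | 9.4 | 134.2 | 9.4 | 417.7 |

(scatter of a reading: 2 mM)

- Overall: starting material -> product, with free catalyst as catalyst.
- Constant volume, constant temperature.
- What is held in complexes is read along with the free species.
- An order is taken over about fifteen percent of the charge, up and down.

- the power of [free catalyst] that the first rate follows, about the charge of the grey run; measure it at two percent of starting material made into product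
- the power of [starting material] that the first rate follows, about the charge of the grey run; measure it at two percent of starting material made into product (one fixed amount of product, the same in the runs compared)
- the green run starts with 100 mM less of starting material than the grey run, and with no product. Compared where both hold the same amount of starting material, once fifteen percent of what the green run was charged with has turned into product, is the green run faster, slower or alike (within a tenth)?
- product in the teal run at 9.4 min, as a share of the starting material charged

I begin with the end state. I take it to be the whole charge as product, because the amber run stands at 417.7 mM of 600 mM at 9.4 min and gained 100 mM over its last interval. To see how fast that end is approached, I read the violet run at 9.4 min and get 0.118 min⁻¹. This is what I carry: the mean constant, the natural logarithm of charge over what is left, divided by the time, a pseudo-first-order constant. The grey run gives 0.0915 min⁻¹, so doubling the catalyst raises the constant with a power of 0.370. The teal run has the charge of the violet run and 3.25 times its catalyst, which gives 0.183 min⁻¹ and a share of 82.1 %.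

But the constant does not belong to the catalyst by itself. The green run, with the catalyst of the grey run, gives 0.0683 min⁻¹, smaller than the grey value, which is a power of 0.421 in the amount. The teal run would work through lower amounts than the violet run, so my figure is too high. If I take a run's typical amount as the geometric mean of charge and remainder, the teal amount is 0.738 times the violet amount. Raised to that power, this brings the constant down to 0.161 min⁻¹. I commit to a share of 78.0 %, with one doubt left standing: the catalyst power comes from a single doubling and is stretched beyond it.

The forecast gives 0.25 for the catalyst order, 1.3 for the order in starting material, alike for the comparison, and 73 % for the teal run, lower than my share, with the words “Teal sits on the plateau”.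

The flask gives 0.49, 1.4, alike and 77.2 %, so the two part on the catalyst order, where the forecast is lower.

    free catalyst + starting material ⇌ catalyst-substrate complex, settled at all times (16.60 M⁻¹)
    catalyst-substrate complex + starting material ⇌ doubly bound catalyst, settled at all times (5.140 M⁻¹)
    doubly bound catalyst → product + catalyst-substrate complex (7.620 min⁻¹)
    starting material → product (0.02886 min⁻¹)
    2 free catalyst ⇌ resting dimer, settled at all times (4190 M⁻¹)

The teal constant is 0.157 min⁻¹, which is 1.33 times the violet 0.118 min⁻¹ for 3.25 times the catalyst. Added catalyst buys so little because free catalyst pairs into the resting dimer. Without that association the teal run reaches 94.3 %, a mean constant of 0.304 min⁻¹.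

The numbers in the tables are calculated from invented constants, and the scatter is random.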